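## Structural features

The target is a 3,7-dioxabicyclo[3.3.0]octane: two tetrahydrofuran rings (ring 1: C1–C2–O3–C4–C5; ring 2: C1–C5–C6–O7–C8) share the C1–C5 bond, C1 carries a tertiary hydroxyl, and C2 and C6 each carry a 3,4-dimethoxyphenyl group. The SMILES reads as (1S,2R,5S,6R): the C1 hydroxyl and H5 lie on opposite faces, so the bicycle is trans-fused, which should cost several kcal/mol against the cis junction of the common furofuran lignans. The four stereocentres are contiguous (C2–C1–C5–C6). Each aryl group is trans to the ring carbon on the neighbouring bridgehead, so the C2 aryl is cis to the C1 hydroxyl and the C6 aryl is trans to C4. The fragile points are the benzylic ether bonds C2–O3 and C6–O7, which ionise readily because the arenes are electron-rich, and H5, whose loss from any species with cationic or carbonyl character at C6 lets the junction relax to cis. The real difficulty is therefore the strained junction: a lactol or hydroxy aldehyde at C2 or C6 should prefer ring-opened forms, so each ring must be closed kinetically, and C5 must not sit next to a free carbonyl for long. The key step exploits the constitutional two-fold character of the bicycle: C2 and C6 are both acetal-type carbons (bonded to O3 and O7) with the same aryl group, so both can be ionised to oxocarbenium ions inside the preformed rings 1 and 2 and intercepted by veratrole para to a methoxy group.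

## Logic of the disconnections

**14 ⇒ 11 + 2 × 12.** The aryl–C2 and aryl–C6 bonds are cut. This removes both arenes and two of the four stereocentres at once and uses the identity of the two aryl groups; 11 keeps only C1 and C5. The leaving groups on C2 and C6 of 11 are methoxy, because they can be installed by acetal exchange without exposing a free hemiacetal. The C1 hydroxyl stays free because an acyl group there would participate at C2. The forward step must ionise two acetals in a strained bicycle without loss of H5 and place each aryl trans to C8 or C4.

**11 ⇒ 10.** The C6–O7 bond of ring 2 is cut; in 10 ring 1 is intact, C6 is an acyclic dimethyl acetal and O8 carries its silyl group. The strained ring closes last, at the more easily ionised acyclic acetal and by its own oxygen, so the only productive path of the C6 cation is intramolecular. The forward step must be kinetic and irreversible and must outrun loss of H5.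

**10 ⇒ 8.** C2 and C6 are traced back to the terminal alkene carbons of the two vinyl groups of 8, and the C2–O3 bond is cut. One oxidative cleavage creates both aldehyde-level carbons. Because O4 is free and O8 is not, the C2 aldehyde (no α-hydrogen) closes the unstrained ring 1 and the C6 aldehyde is capped as its acetal. The demand is that C6 is acetalised before C5 can epimerise.

**8 ⇒ 7.** The O4 protecting group is restored. It is needed one step earlier as a chelating ether and must leave in the presence of two alkenes, a silyl ether and a tertiary allylic alcohol, which points to an oxidatively cleaved benzyl-type ether.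

**7 ⇒ 5 + 6.** The C1–C2 bond is cut. The tertiary carbinol C1 is made from a ketone next to the existing centre C5, so C1 needs no reagent control. The demand is 1,2-induction from C5 through a chelate with O4, and a ketone that survives a basic nucleophile although C5 is α to the carbonyl, allylic and β-alkoxy.

**5 ⇒ 4 ⇒ 3.** Functional-group changes only: the ketone of 5 is the oxidised carbinol of 4, and 4 is 3 with its primary hydroxyl protected. The carbinol centre of 3 is a disposable by-product of the C–C bond formation. The demands are selective alkylation of the primary oxygen of a 1,3-diol and an oxidation that leaves C5 alone.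

**3 ⇒ 1 + 2.** The C1–C5 bond is cut by a catalytic enantioselective carbonyl (hydroxymethyl)allylation. This sets C5, the only centre bought with a chiral catalyst, and brings in the C4 hydroxymethyl and the C6 vinyl group from two commercial compounds. The demand is high enantio- and anti-diastereoselectivity, because the minor diastereomer carries the opposite C5 configuration into 5.

## Other disconnections considered

**Alternative 1:** The cut is C1–C2. The C1 ketone A1, with a 3,4-dimethoxybenzyl ether on O3, is irradiated; the excited carbonyl abstracts a benzylic hydrogen from C2 (the γ position is the ether oxygen), and the 1,5-biradical couples to the ring 1 tetrahydrofuranol A2 (Norrish–Yang cyclisation).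
- In its favour: ring 1, the tertiary carbinol and C2 arise in one neutral step, and the C2 aryl group is built in with no question of arene regiochemistry.
- Against it here: A1 is an α-silyloxy ketone prone to α-cleavage, with C5 α to the carbonyl and β-alkoxy. Two electron-rich arenes compete for light. Nothing strongly biases the biradical to close with C8 trans to C6. Ring 2 must still be closed trans-fused after A2.
- Comparison: it forms one ring, one C–C bond and two centres (C1, C2), against two C–C bonds and two centres (C2, C6) in the chosen step. Having no oxocarbenium ion next to H5 is a point on which alternative 1 is the better plan, as is its freedom from arene regiochemistry. On step economy it is worse: both aryl fragments are made separately and at least three steps follow A2, whereas the chosen step ends the synthesis.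

**Alternative 2:** The cut is C4–C5. Rh2(OAc)4 converts the diazo ketone A3 into a carbenoid at C5 that inserts into a C–H bond of the O3 methyl group, closing ring 1 to give A4.
- In its favour: C4 comes from a methyl ether, the C2 aryl is in place, and C1 is locked beforehand as a spiro acetonide.
- Against it here: a methyl C–H bond is the least reactive insertion site, and the carbenoid has the electron-rich C2 arene within reach. C5, which decides the ring junction, is created α to an aryl ketone and is therefore epimerisable. Ketone reduction (C6), acetonide removal and the trans ring closure still follow.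
- Comparison: it forms one ring, one C–C bond and one centre. It is the equal or better of the chosen plan in that no strained ring exists when the key bond forms, and better in that C1 is secure and protected. It moves the hazard from a cation at C6 to an acidic C5–H. Step economy is worse (diazo transfer before, four or more steps after).

**Alternative 3:** The cuts are C4–C5 and C6–O7. Photoreduction of the N-acyloxyphthalimide A5 releases CO2 and an O3–CH2 radical that cyclises 5-exo onto C5 of the styrene; the benzylic C6 radical is oxidised to the cation and captured by the O8 silyl ether, giving A6, the 1-O-triethylsilyl ether of 14.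
- In its favour: two rings, one C–C and one C–O bond and two centres form in one step.
- Against it here: C5 is set in the radical cyclisation with little to bias C6 trans to C8, because the two C1 substituents are similar in size. The isomer with C6 cis to C8 would close the unstrained cis ring faster, so the wrong junction is the likelier course. The arenes are oxidisable under crossover conditions, and A5 needs C1 and C2 set in a longer sequence.
- Comparison: closing the strained ring by kinetic cation capture is a point on which alternative 3 is the better plan, and it is also better on arene regiochemistry and over-arylation. It is equal to the chosen plan in late-stage economy (one desilylation) and in the H5 hazard at a C6 cation. It is worse in control of the ring junction and in the length of the precursor synthesis.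

Key step: step 8

Remarks on the chemistry (assumptions):
- The target is taken as written, (1S,2R,5S,6R), trans-fused; it is not "corrected" to the cis-fused lignan series. C1 and C5 keep the same spatial sense throughout; C5 changes descriptor (R in 3–11, S in 13–14) only through CIP priorities.
- The bicycle numbering (C1, C2, O3, C4, C5, C6, O7, C8) is used for all intermediates, including open-chain ones.
- In step 1 the (S)-ligand is assigned by analogy with related anti-selective iridium allylations; if the sense proves opposite, the (R)-ligand is used and nothing else changes.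
- Methoxy is preferred to acetoxy as the anomeric leaving group of the key-step precursor: an anomeric acetate would require acylating a trans-fused bis-hemiacetal that should not be the resting form of its hydroxy aldehyde.

## Steps

Step 1
Reactants: 1 (tert-butyldimethylsilyloxy)acetaldehyde; 2 4-vinyl-1,3-dioxolan-2-one (vinyl ethylene carbonate, racemic)
Product: 3 (2R,3S)-4-[(tert-butyldimethylsilyl)oxy]-2-ethenylbutane-1,3-diol
Conditions: [Ir(cod)Cl]2 (2.5 mol %), (S)-SEGPHOS (5 mol %), 4-chloro-3-nitrobenzoic acid (10 mol %), K3PO4 (5 mol %), i-PrOH (2 equiv), THF, 60 °C
Reagents that add atoms: none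
Why: Iridium-catalysed transfer-hydrogenative carbonyl (hydroxymethyl)allylation: decarboxylative ionisation of either enantiomer of 2 gives the same alkoxy-substituted π-allyl iridium species, which adds to 1 through a closed chair transition state to give the anti adduct, 2-propanol being the terminal reductant. The chiral bisphosphine fixes C5 (2R in 3), the only centre carried on; the carbinol centre formed with it is erased in step 3.

Step 2
Reactants: 3 (2R,3S)-4-[(tert-butyldimethylsilyl)oxy]-2-ethenylbutane-1,3-diol
Product: 4 (2S,3R)-1-[(tert-butyldimethylsilyl)oxy]-3-{[(4-methoxyphenyl)methoxy]methyl}pent-4-en-2-ol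
Conditions: Bu2SnO, PhMe, reflux (azeotropic removal of water); then PMBCl, Bu4NI (cat.), 80 °C
Reagents that add atoms: 4-methoxybenzyl chloride, COc1ccc(CCl)cc1
Why: Regioselective O-alkylation through a dibutylstannylene acetal: the six-membered stannylene of the 1,3-diol is alkylated at the primary oxygen. A 4-methoxybenzyl ether is chosen for O4 because it chelates magnesium in step 4 and can be removed oxidatively in the presence of alkenes.

Step 3
Reactants: 4 (2S,3R)-1-[(tert-butyldimethylsilyl)oxy]-3-{[(4-methoxyphenyl)methoxy]methyl}pent-4-en-2-ol
Product: 5 (3R)-1-[(tert-butyldimethylsilyl)oxy]-3-{[(4-methoxyphenyl)methoxy]methyl}pent-4-en-2-one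
Conditions: Dess–Martin periodinane, pyridine, CH2Cl2, 0 °C
Reagents that add atoms: none
Why: Dess–Martin oxidation of the secondary carbinol under buffered, non-basic conditions; 5 is used at once because C5 is α to the ketone, allylic and β-alkoxy.

Step 4
Reactants: 5 (3R)-1-[(tert-butyldimethylsilyl)oxy]-3-{[(4-methoxyphenyl)methoxy]methyl}pent-4-en-2-one; 6 vinylmagnesium bromide
Product: 7 (3S,4R)-3-{[(tert-butyldimethylsilyl)oxy]methyl}-4-{[(4-methoxyphenyl)methoxy]methyl}hexa-1,5-dien-3-ol
Conditions: MgBr2·OEt2, CH2Cl2, −78 °C; then 6 (THF solution), −78 °C
Reagents that add atoms: none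
Why: Chelation-controlled Grignard addition: magnesium bridges the carbonyl oxygen and the O4 ether in a six-membered chelate and the vinyl group enters on the face away from the C5 vinyl group, which sets C1 (3S in 7) with its hydroxyl syn to C6 in the C8–C1–C5–C4 zigzag, the relationship that later becomes the trans ring junction. The bulky silyl ether on O8 disfavours the competing five-membered chelate, and the low temperature limits enolisation.

Step 5
Reactants: 7 (3S,4R)-3-{[(tert-butyldimethylsilyl)oxy]methyl}-4-{[(4-methoxyphenyl)methoxy]methyl}hexa-1,5-dien-3-ol
Product: 8 (2R,3S)-3-{[(tert-butyldimethylsilyl)oxy]methyl}-2-ethenylpent-4-ene-1,3-diol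
Conditions: DDQ, CH2Cl2/pH 7 buffer, 0 °C
Reagents that add atoms: none
Why: Oxidative cleavage of the 4-methoxybenzyl ether by DDQ (hydride abstraction, then hydrolysis of the oxocarbenium ion); the silyl ether, both alkenes and the tertiary allylic alcohol are inert, and water keeps O1 from closing an anisylidene acetal.

Step 6
Reactants: 8 (2R,3S)-3-{[(tert-butyldimethylsilyl)oxy]methyl}-2-ethenylpent-4-ene-1,3-diol
Product: 10 (3S,4R)-3-{[(tert-butyldimethylsilyl)oxy]methyl}-4-(dimethoxymethyl)-2-methoxyoxolan-3-ol (anomer mixture), via lactol aldehyde 9 (not isolated)
Conditions: O3, CH2Cl2/MeOH, −78 °C; Me2S, −78 °C → rt; then CH(OMe)3, PPTS, MeOH, rt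
Reagents that add atoms: ozone, [O-][O+]=O; methanol, CO; trimethyl orthoformate, COC(OC)OC
Why: Ozonolysis of both vinyl groups with reductive work-up, then acid-catalysed acetalisation: the C2 aldehyde, which has no α-hydrogen, is caught by O4 as the unstrained ring 1 lactol 9 and becomes the methyl furanoside, while the epimerisable C6 aldehyde is capped as its dimethyl acetal. Orthoformate keeps the medium anhydrous so that the oxygen-bridged C2–O–C6 acetal typical of 1,4-dialdehydes is not retained, and PPTS is mild enough to spare the neopentyl-type silyl ether.

Step 7
Reactants: 10 (3S,4R)-3-{[(tert-butyldimethylsilyl)oxy]methyl}-4-(dimethoxymethyl)-2-methoxyoxolan-3-ol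
Product: 11 (1S,5R)-2,6-dimethoxy-3,7-dioxabicyclo[3.3.0]octan-1-ol (trans-fused, anomer mixture)
Conditions: TMSOTf (0.2 equiv), 4 Å MS, CH2Cl2 (dilute), −78 → −40 °C; Et3N
Reagents that add atoms: none
Why: Lewis-acid-catalysed intramolecular acetal exchange with a silyl ether as nucleophile: the acyclic C6 acetal ionises first, O8 attacks in a 5-exo sense and the silyl group leaves as its methyl ether, so the strained trans-fused ring 2 is closed kinetically and irreversibly at low temperature and not by an equilibrium. C1 and C5 are not touched, the ring 1 acetal is deactivated by the neighbouring carbinol, and both anomers at C2 and C6 are usable.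

Step 8
Reactants: 11 (1S,5R)-2,6-dimethoxy-3,7-dioxabicyclo[3.3.0]octan-1-ol; 12 veratrole (1,2-dimethoxybenzene)
Product: 14 (1S,2R,5S,6R)-2,6-bis(3,4-dimethoxyphenyl)-3,7-dioxabicyclo[3.3.0]octan-1-ol, via mono-aryl acetal 13 (not isolated)
Conditions: 12 (3 equiv), BF3·OEt2 (3 equiv), 4 Å MS, CH2Cl2, −78 → −30 °C; sat. NaHCO3 at −30 °C
Reagents that add atoms: none
Why: BF3·OEt2 removes the anomeric methoxy groups one after the other, first at the less deactivated C6 (cation O7=C6, leading to 13) and then at C2 (cation O3=C2), and each oxocarbenium ion is attacked by 12 through the position para to one methoxy group, its normal site of electrophilic substitution, which gives the 3,4-dimethoxyphenyl pattern directly. The closest known reaction type is the Lewis acid Friedel–Crafts C-arylation of furanosyl acetals and acetates by electron-rich arenes (aryl C-glycoside synthesis), used here twice in one trans-fused substrate. No ring closes: two aryl–carbon bonds and the stereocentres C2 and C6 are formed. At both centres the controlling element is the locked conformation of the trans-fused bicycle: only in the target configuration is the aryl group pseudo-equatorial and trans to the ring carbon on the neighbouring bridgehead (C8 for C2, C4 for C6), whereas the epimer has the aryl nearly eclipsed with C8 or in a 1,3-relationship with the axial C1 hydroxyl. Kinetic attack on the inside face of the envelope cations could favour the other face, so the step relies on product stability: 2-aryl tetrahydrofurans with p-alkoxyaryl groups re-ionise at the benzylic C–O bond under the same Lewis acid (the pathway of acid epimerisation in furofuran lignans) and should drain to the diequatorial isomer. The selectivities needed are para attack on the arene, no loss of H5 from the C6 cation and no second arylation of a re-opened benzylic cation; low temperature, a non-basic medium, a limited excess of 12 and a cold quench address them. The C1 hydroxyl is left free on purpose: BF3·OEt2 tolerates it, it is the smallest possible cis neighbour for the C2 aryl group, and an ester there would participate and deliver the C2 epimer.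

## Compound list

1 | (tert-butyldimethylsilyloxy)acetaldehyde | O=CCO[Si](C)(C)C(C)(C)C | starting material
2 | 4-vinyl-1,3-dioxolan-2-one (vinyl ethylene carbonate, racemic) | C=CC1COC(=O)O1 | starting material
3 | (2R,3S)-4-[(tert-butyldimethylsilyl)oxy]-2-ethenylbutane-1,3-diol | CC(C)(C)[Si](C)(C)OC[C@@H](O)[C@H](C=C)CO | intermediate
4 | (2S,3R)-1-[(tert-butyldimethylsilyl)oxy]-3-{[(4-methoxyphenyl)methoxy]methyl}pent-4-en-2-ol | CC(C)(C)[Si](C)(C)OC[C@@H](O)[C@H](C=C)COCc1ccc(OC)cc1 | intermediate
5 | (3R)-1-[(tert-butyldimethylsilyl)oxy]-3-{[(4-methoxyphenyl)methoxy]methyl}pent-4-en-2-one | CC(C)(C)[Si](C)(C)OCC(=O)[C@H](C=C)COCc1ccc(OC)cc1 | intermediate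
6 | vinylmagnesium bromide | C=C[Mg]Br | starting material
7 | (3S,4R)-3-{[(tert-butyldimethylsilyl)oxy]methyl}-4-{[(4-methoxyphenyl)methoxy]methyl}hexa-1,5-dien-3-ol | CC(C)(C)[Si](C)(C)OC[C@](O)(C=C)[C@H](C=C)COCc1ccc(OC)cc1 | intermediate
8 | (2R,3S)-3-{[(tert-butyldimethylsilyl)oxy]methyl}-2-ethenylpent-4-ene-1,3-diol | CC(C)(C)[Si](C)(C)OC[C@](O)(C=C)[C@H](C=C)CO | intermediate
9 | (3R,4S)-4-{[(tert-butyldimethylsilyl)oxy]methyl}-4,5-dihydroxyoxolane-3-carbaldehyde (lactol aldehyde, anomer mixture, not isolated) | OC1OC[C@@H](C=O)[C@]1(O)CO[Si](C)(C)C(C)(C)C | intermediate
10 | (3S,4R)-3-{[(tert-butyldimethylsilyl)oxy]methyl}-4-(dimethoxymethyl)-2-methoxyoxolan-3-ol (anomer mixture) | COC1OC[C@@H](C(OC)OC)[C@]1(O)CO[Si](C)(C)C(C)(C)C | intermediate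
11 | (1S,5R)-2,6-dimethoxy-3,7-dioxabicyclo[3.3.0]octan-1-ol (trans-fused, anomer mixture) | COC1OC[C@H]2C(OC)OC[C@]12O | intermediate
12 | veratrole (1,2-dimethoxybenzene) | COc1ccccc1OC | starting material
13 | (1S,5S,6R)-6-(3,4-dimethoxyphenyl)-2-methoxy-3,7-dioxabicyclo[3.3.0]octan-1-ol (mono-aryl acetal, not isolated) | COC1OC[C@H]2[C@H](c3ccc(OC)c(OC)c3)OC[C@]12O | intermediate
14 | (1S,2R,5S,6R)-2,6-bis(3,4-dimethoxyphenyl)-3,7-dioxabicyclo[3.3.0]octan-1-ol | COc1ccc([C@H]2OC[C@H]3[C@H](c4ccc(OC)c(OC)c4)OC[C@]23O)cc1OC | target

## Step count and least certain steps

Total step count: 8. Longest linear sequence: 8 steps (1 → 14).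

**Step 8 (key step).** The most likely failure is deprotonation at C5 of the strained C6 oxocarbenium ion, or of a re-opened benzylic cation, because this relieves the trans junction and leads to the cis series or to aromatisation with loss of the C1 hydroxyl. Second is entry of the arene on the inside face at C2 without later equilibration, because torsional preference in the locked envelope opposes the steric preference. Fallback, setting out from 10 and rejoining at 14: both aryl groups are introduced before ring 2 exists. Treatment of 10 with 12 and BF3·OEt2 at −78 °C should arylate the unstrained ring 1 acetal and the acyclic C6 acetal once each, giving (2R,3S,4S)-3-{[(tert-butyldimethylsilyl)oxy]methyl}-2-(3,4-dimethoxyphenyl)-4-[(3,4-dimethoxyphenyl)(methoxy)methyl]oxolan-3-ol F1. On warming with catalytic TMSOTf the benzylic methyl ether of F1 should ionise and the O8 silyl ether close ring 2 by cycloetherification, the aryl group settling pseudo-equatorial, to give 14. No oxocarbenium ion is then generated inside the strained bicycle.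

**Step 7.** The most likely failure is loss of H5 from the acyclic C6 methoxycarbenium ion (enol ether formation and scrambling of C5) competing with slow attack of the hindered silyl ether, because the closure forms a strained ring. Fallback, setting out from 7 and rejoining at 11: the order of ring closures is reversed so that the strained ring closes at C2, whose cation has no β-hydrogen. TBAF frees O8 to give (2S,3R)-2-ethenyl-3-{[(4-methoxyphenyl)methoxy]methyl}pent-4-ene-1,2-diol F2. Ozonolysis and acetalisation as in step 6 tie C6 into the unstrained ring 2 and leave C2 as a dimethyl acetal, giving (3S,4R)-3-(dimethoxymethyl)-5-methoxy-4-{[(4-methoxyphenyl)methoxy]methyl}oxolan-3-ol F3. DDQ frees O4 to give (3S,4R)-3-(dimethoxymethyl)-4-(hydroxymethyl)-5-methoxyoxolan-3-ol F4. CSA with 5 Å molecular sieves at high dilution then closes ring 1 by equilibrium acetal exchange driven by removal of methanol, giving 11.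

**Step 4.** The most likely failure is enolisation of 5 by the basic Grignard reagent (racemisation at C5, migration of the alkene into conjugation or β-elimination of the O4 ether), with erosion of chelation control by THF as a lesser concern. Fallback, setting out from 5 and rejoining at 7: ethynylmagnesium bromide, a far weaker base, is added under the same chelating conditions to give (3R,4R)-3-{[(tert-butyldimethylsilyl)oxy]methyl}-4-{[(4-methoxyphenyl)methoxy]methyl}hex-5-en-1-yn-3-ol F5. Semi-hydrogenation over Pd/CaCO3–Pb(OAc)2 with quinoline and H2 then converts the alkyne into the vinyl group of 7.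

## Further compounds

F1 | step 8 | (2R,3S,4S)-3-{[(tert-butyldimethylsilyl)oxy]methyl}-2-(3,4-dimethoxyphenyl)-4-[(3,4-dimethoxyphenyl)(methoxy)methyl]oxolan-3-ol | COc1ccc(cc1OC)[C@H]1OC[C@@H](C(OC)c2ccc(OC)c(OC)c2)[C@]1(O)CO[Si](C)(C)C(C)(C)C
F2 | step 7 | (2S,3R)-2-ethenyl-3-{[(4-methoxyphenyl)methoxy]methyl}pent-4-ene-1,2-diol | OC[C@](O)(C=C)[C@H](C=C)COCc1ccc(OC)cc1
F3 | step 7 | (3S,4R)-3-(dimethoxymethyl)-5-methoxy-4-{[(4-methoxyphenyl)methoxy]methyl}oxolan-3-ol | COC1OC[C@](O)(C(OC)OC)[C@H]1COCc1ccc(OC)cc1
F4 | step 7 | (3S,4R)-3-(dimethoxymethyl)-4-(hydroxymethyl)-5-methoxyoxolan-3-ol | COC1OC[C@](O)(C(OC)OC)[C@H]1CO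
F5 | step 4 | (3R,4R)-3-{[(tert-butyldimethylsilyl)oxy]methyl}-4-{[(4-methoxyphenyl)methoxy]methyl}hex-5-en-1-yn-3-ol | CC(C)(C)[Si](C)(C)OC[C@](O)(C#C)[C@H](C=C)COCc1ccc(OC)cc1
A1 | alternative 1 | 1,4-bis[(tert-butyldimethylsilyl)oxy]-4-(3,4-dimethoxyphenyl)-3-{[(3,4-dimethoxyphenyl)methoxy]methyl}butan-2-one, C5 and C6 configured as in 14 | COc1ccc(COC[C@@H]([C@@H](O[Si](C)(C)C(C)(C)C)c2ccc(OC)c(OC)c2)C(=O)CO[Si](C)(C)C(C)(C)C)cc1OC
A2 | alternative 1 | 4-[(tert-butyldimethylsilyl)oxy(3,4-dimethoxyphenyl)methyl]-3-{[(tert-butyldimethylsilyl)oxy]methyl}-2-(3,4-dimethoxyphenyl)oxolan-3-ol, configured as in 14 | COc1ccc(cc1OC)[C@H]2OC[C@@H]([C@@H](O[Si](C)(C)C(C)(C)C)c3ccc(OC)c(OC)c3)[C@]2(O)CO[Si](C)(C)C(C)(C)C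
A3 | alternative 2 | 2-diazo-1-(3,4-dimethoxyphenyl)-2-{4-[(3,4-dimethoxyphenyl)(methoxy)methyl]-2,2-dimethyl-1,3-dioxolan-4-yl}ethan-1-one, C1 and C2 configured as in 14 | COc1ccc(cc1OC)[C@@H](OC)[C@@]2(COC(C)(C)O2)C(=[N+]=[N-])C(=O)c3ccc(OC)c(OC)c3
A4 | alternative 2 | (3,4-dimethoxyphenyl)[6-(3,4-dimethoxyphenyl)-2,2-dimethyl-1,3,7-trioxaspiro[4.4]nonan-9-yl]methanone, configured as in 14 | COc1ccc(cc1OC)[C@H]2OC[C@@H](C(=O)c3ccc(OC)c(OC)c3)[C@]24COC(C)(C)O4
A5 | alternative 3 | 1,3-dioxoisoindolin-2-yl 2-{[(E)-1,4-bis(3,4-dimethoxyphenyl)-2-(triethylsilyloxy)-2-[(triethylsilyloxy)methyl]but-3-en-1-yl]oxy}acetate, C1 and C2 configured as in 14 | CC[Si](CC)(CC)OC[C@@](O[Si](CC)(CC)CC)(/C=C/c1ccc(OC)c(OC)c1)[C@H](OCC(=O)ON2C(=O)c3ccccc3C2=O)c4ccc(OC)c(OC)c4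
A6 | alternative 3 | 1-O-triethylsilyl ether of 14 | COc1ccc([C@H]2OC[C@H]3[C@H](c4ccc(OC)c(OC)c4)OC[C@]23O[Si](CC)(CC)CC)cc1OC
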